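**Strategy.** Both halves of the target are the same aryl(trimethyl)cyclopentane, so it is traced to one monomer, the dimethyl ether 12, whose aryl CH3 (as benzylzinc) is joined to the ring carbon between OMe and CH3 of a second molecule (as bromide). The cyclopentane is made by an enantioselective (3+2) annulation: a 1,1-dimethyl-2-siloxyallyl cation adds to an achiral isopropenylarene and closes the ring CH2–CH2 bond and the C(CH3)2–C(aryl)(CH3) bond in one operation. Run once, this step supplies the cyclopentane of both halves. It exploits the vicinal quaternary carbons of the cyclopentane ring: the aryl-bearing one passes through an o-methoxy-stabilised benzylic cation that is captured inside a chiral ion pair.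

Key step: step 3

Remark: the sense of induction of the ion-pair catalyst cannot be predicted with certainty. The catalyst antipode that gives ketone 10 with the (R) configuration is to be identified in a first screen, and the configuration confirmed by X-ray analysis (anomalous dispersion) of bromide 13.

Step 1
Reactants: 1 3-hydroxy-3-methylbutan-2-one
Product: 3 3-methyl-2,3-bis(triethylsilyloxy)but-1-ene, via 3-methyl-3-(triethylsilyloxy)butan-2-one 2 (not isolated)
Conditions: TESOTf (2.3 equiv), Et3N (3 equiv), CH2Cl2, 0 °C → rt
Reagents that add atoms: triethylsilyl triflate, CC[Si](CC)(CC)OS(=O)(=O)C(F)(F)F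
Why: O-silylation of the tertiary alcohol followed by silyl enol ether formation (R3SiOTf/Et3N soft enolisation) should give a single regioisomer, because only the CH3 side of the ketone can enolise.

Step 2
Reactants: 4 3,4-dimethoxytoluene
Product: 7 1,2-dimethoxy-5-methyl-3-(prop-1-en-2-yl)benzene, via (2,3-dimethoxy-5-methylphenyl)lithium 5 (not isolated), via (2,3-dimethoxy-5-methylphenyl)zinc chloride 6 (not isolated)
Conditions: n-BuLi, TMEDA, Et2O, 0 °C → rt; ZnCl2, THF, 0 °C; 2-bromopropene, Pd(PPh3)4 (3 mol%), 50 °C
Reagents that add atoms: 2-bromopropene, CC(Br)=C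
Why: Directed ortho-lithiation should occur at the unhindered position ortho to OMe (the other ortho site is flanked by the CH3 group), and transmetalation to zinc followed by Negishi coupling installs the isopropenyl group.

Step 3
Reactants: 7 1,2-dimethoxy-5-methyl-3-(prop-1-en-2-yl)benzene, 3 3-methyl-2,3-bis(triethylsilyloxy)but-1-ene
Product: 10 (3R)-3-(2,3-dimethoxy-5-methylphenyl)-2,2,3-trimethylcyclopentan-1-one, via 1,1-dimethyl-2-(triethylsilyloxy)allyl cation triflate 8 (not isolated), via tertiary benzylic cation 9 (not isolated)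
Conditions: 3 (1.5 equiv, slow addition), TESOTf (20 mol%), chiral tert-leucine-derived arylpyrrolidine amide squaramide (10 mol%), MTBE, −78 → −40 °C; aq. NaHCO3
Reagents that add atoms: none
Why: Proposed new method: the squaramide·TESOTf complex should silylate the tertiary OSiEt3 group of 3 and expel (Et3Si)2O to give the siloxyallyl cation 8 as a chiral ion pair, whose unsubstituted CH2 terminus attacks the CH2 terminus of the styrene (CH2–CH2 bond) to give the benzylic cation 9; the tetrasubstituted enol silane carbon then closes onto that cation (CMe2–C(Ar)Me bond) and the O-silyl oxocarbenium ion returns Et3Si+ to triflate. The closest known reactions are the racemic (3+2) annulations of iron- and siloxy-oxyallyl cations with α-methylstyrenes, the squaramide/silyl triflate (4+3) cycloaddition of siloxyallyl cations with furans, and the enantioconvergent squaramide/silyl triflate SN1 allylation of tertiary benzylic cations; an enantioselective oxyallyl–styrene (3+2) itself has not been shown. The cyclopentanone ring is closed stepwise, the second bond by a 5-(enolendo)-exo-trig C-attack of the enol silane on the carbenium carbon, which is feasible because the electrophile is a free planar cation and not a displaceable leaving group. The only new stereocentre, C3 of the cyclopentanone, is set in this ring closure by catalyst control: the planar o-methoxy-stabilised cation sits in the squaramide–triflate ion pair with one face shielded, and the catalyst antipode is chosen to give the (R)-ketone. The step needs head-to-tail regioselectivity, secured by the Markovnikov polarity of the α-methylstyrene and by attack through the less hindered allyl terminus, and chemoselectivity for the alkene over the arene, secured by the higher π-nucleophilicity of the 1,1-disubstituted styrene; slow addition of 3 suppresses its self-alkylation.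

Step 4
Reactants: 10 (3R)-3-(2,3-dimethoxy-5-methylphenyl)-2,2,3-trimethylcyclopentan-1-one
Product: 12 1,2-dimethoxy-5-methyl-3-[(1S)-1,2,2-trimethylcyclopentyl]benzene, via ketone hydrazone 11 (not isolated)
Conditions: N2H4·H2O, KOH, diethylene glycol, 130 °C then 200 °C
Reagents that add atoms: none
Why: Wolff–Kishner reduction (Huang-Minlon modification), as used on hindered cuparenone-type ketones, should remove the carbonyl group without touching the non-enolisable quaternary stereocentre, whose descriptor changes from R to S only because the CIP priorities change.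

Step 5
Reactants: 12 1,2-dimethoxy-5-methyl-3-[(1S)-1,2,2-trimethylcyclopentyl]benzene
Product: 13 2-bromo-3,4-dimethoxy-1-methyl-5-[(1S)-1,2,2-trimethylcyclopentyl]benzene
Conditions: NBS, MeCN, 0 °C → rt, dark
Reagents that add atoms: N-bromosuccinimide, O=C1CCC(=O)N1Br
Why: Electrophilic aromatic bromination under ionic conditions should go to the position between OMe and CH3 (ortho to the unhindered methoxy group), because the only other free ring position is flanked by the quaternary cyclopentyl carbon.

Step 6
Reactants: 12 1,2-dimethoxy-5-methyl-3-[(1S)-1,2,2-trimethylcyclopentyl]benzene, 13 2-bromo-3,4-dimethoxy-1-methyl-5-[(1S)-1,2,2-trimethylcyclopentyl]benzene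
Product: 16 2-{[3,4-dimethoxy-5-[(1S)-1,2,2-trimethylcyclopentyl]phenyl]methyl}-3,4-dimethoxy-1-methyl-5-[(1S)-1,2,2-trimethylcyclopentyl]benzene, via benzylpotassium 14 (not isolated), via benzylzinc chloride 15 (not isolated)
Conditions: 12, n-BuLi, KOt-Bu, 2,2,6,6-tetramethylpiperidine, THF, −78 °C; ZnCl2, −78 °C → rt; 13, Pd(OAc)2 (3 mol%), SPhos (6 mol%), THF, 60 °C
Reagents that add atoms: none
Why: Benzylic (lateral) metalation of 12 with the mixed Li/K amide base, transmetalation to zinc and Negishi cross-coupling with the di-ortho-substituted aryl bromide 13 should join the aryl CH2 of one monomer to the ring carbon of the other without touching either quaternary stereocentre.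

Step 7
Reactants: 16 2-{[3,4-dimethoxy-5-[(1S)-1,2,2-trimethylcyclopentyl]phenyl]methyl}-3,4-dimethoxy-1-methyl-5-[(1S)-1,2,2-trimethylcyclopentyl]benzene
Product: 18 3-{[3,4-dihydroxy-5-[(1S)-1,2,2-trimethylcyclopentyl]phenyl]methyl}-4-methyl-6-[(1S)-1,2,2-trimethylcyclopentyl]benzene-1,2-diol, via bis(bromodioxaborole) 17 (not isolated)
Conditions: BBr3 (6 equiv), CH2Cl2, −78 °C → rt; degassed H2O, argon
Reagents that add atoms: none
Why: Lewis acid cleavage of the four aryl methyl ethers by BBr3, with hydrolysis of the aryloxyboron species on work-up, should free both catechols while the quaternary stereocentres and the diarylmethane stay intact.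

**Compound list**

1 | 3-hydroxy-3-methylbutan-2-one | CC(=O)C(C)(C)O | starting material
2 | 3-methyl-3-(triethylsilyloxy)butan-2-one | CC(=O)C(C)(C)O[Si](CC)(CC)CC | intermediate (not isolated)
3 | 3-methyl-2,3-bis(triethylsilyloxy)but-1-ene | C=C(O[Si](CC)(CC)CC)C(C)(C)O[Si](CC)(CC)CC | intermediate
4 | 3,4-dimethoxytoluene | COc1ccc(C)cc1OC | starting material
5 | (2,3-dimethoxy-5-methylphenyl)lithium | [Li]c1cc(C)cc(OC)c1OC | intermediate (not isolated)
6 | (2,3-dimethoxy-5-methylphenyl)zinc chloride | Cl[Zn]c1cc(C)cc(OC)c1OC | intermediate (not isolated)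
7 | 1,2-dimethoxy-5-methyl-3-(prop-1-en-2-yl)benzene | COc1cc(C)cc(C(C)=C)c1OC | intermediate
8 | 1,1-dimethyl-2-(triethylsilyloxy)allyl cation triflate | C[C+](C)C(=C)O[Si](CC)(CC)CC.[O-]S(=O)(=O)C(F)(F)F | intermediate (not isolated)
9 | 2-(2,3-dimethoxy-5-methylphenyl)-6-methyl-5-(triethylsilyloxy)hept-5-en-2-ylium triflate (tertiary benzylic cation) | COc1cc(C)cc([C+](C)CCC(O[Si](CC)(CC)CC)=C(C)C)c1OC.[O-]S(=O)(=O)C(F)(F)F | intermediate (not isolated)
10 | (3R)-3-(2,3-dimethoxy-5-methylphenyl)-2,2,3-trimethylcyclopentan-1-one | COc1cc(C)cc([C@@]2(C)CCC(=O)C2(C)C)c1OC | intermediate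
11 | [(3S)-3-(2,3-dimethoxy-5-methylphenyl)-2,2,3-trimethylcyclopentylidene]hydrazine (ketone hydrazone) | COc1cc(C)cc([C@@]2(C)CCC(=NN)C2(C)C)c1OC | intermediate (not isolated)
12 | 1,2-dimethoxy-5-methyl-3-[(1S)-1,2,2-trimethylcyclopentyl]benzene (herbertenediol dimethyl ether) | COc1cc(C)cc([C@@]2(C)CCCC2(C)C)c1OC | intermediate
13 | 2-bromo-3,4-dimethoxy-1-methyl-5-[(1S)-1,2,2-trimethylcyclopentyl]benzene | COc1c(Br)c(C)cc([C@@]2(C)CCCC2(C)C)c1OC | intermediate
14 | {3,4-dimethoxy-5-[(1S)-1,2,2-trimethylcyclopentyl]phenyl}methylpotassium (benzylpotassium) | [K]Cc1cc(OC)c(OC)c([C@@]2(C)CCCC2(C)C)c1 | intermediate (not isolated)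
15 | {3,4-dimethoxy-5-[(1S)-1,2,2-trimethylcyclopentyl]phenyl}methylzinc chloride (benzylzinc chloride) | Cl[Zn]Cc1cc(OC)c(OC)c([C@@]2(C)CCCC2(C)C)c1 | intermediate (not isolated)
16 | 2-{[3,4-dimethoxy-5-[(1S)-1,2,2-trimethylcyclopentyl]phenyl]methyl}-3,4-dimethoxy-1-methyl-5-[(1S)-1,2,2-trimethylcyclopentyl]benzene | Cc1cc([C@@]2(C)CCCC2(C)C)c(OC)c(OC)c1Cc1cc(OC)c(OC)c([C@@]2(C)CCCC2(C)C)c1 | intermediate
17 | bis(2-bromo-1,3,2-benzodioxaborole) derived from 18 | Cc1cc([C@@]2(C)CCCC2(C)C)c2OB(Br)Oc2c1Cc1cc2OB(Br)Oc2c([C@@]2(C)CCCC2(C)C)c1 | intermediate (not isolated)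
18 | 3-{[3,4-dihydroxy-5-[(1S)-1,2,2-trimethylcyclopentyl]phenyl]methyl}-4-methyl-6-[(1S)-1,2,2-trimethylcyclopentyl]benzene-1,2-diol | Cc1cc([C@@]2(C)CCCC2(C)C)c(O)c(O)c1Cc1cc(O)c(O)c([C@@]2(C)CCCC2(C)C)c1 | target

**Total step count:** 7 steps (step 1 is a one-step side branch).
**Longest linear sequence:** 6 steps (steps 2 to 7, from 3,4-dimethoxytoluene).

**Steps most likely to fail**

Step 3 (Proposed new method). The benzylic cation may lose a proton before the hindered ring closure, the enol silane may alkylate itself, or the ion pair may discriminate the two faces of the cation poorly. The fallback sets out from 7. The styrene is heated with 1,3-dibromo-3-methylbutan-2-one F1 (prepared by dibromination of 3-methylbutan-2-one with Br2) and Fe2(CO)9 in benzene at 55 °C. This is the established reductive iron-oxyallyl (3+2) annulation of α-methylstyrenes and should give the racemic ketone F2. Preparative chromatography on a chiral stationary phase then separates the (R)-enantiomer, which is compound 10 and rejoins the route there, from the (S)-ketone F3.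

Step 6. Ring metalation ortho to OMe may compete with benzylic metalation, and slow oxidative addition at the di-ortho-substituted bromide may lead to homocoupling of the benzylzinc. The fallback sets out from 12 and 13. The aryl CH3 of 12 is oxidised with DDQ in aqueous acetic acid (benzylic oxidation of a p-alkoxytoluene) to 3,4-dimethoxy-5-[(1S)-1,2,2-trimethylcyclopentyl]benzaldehyde F4. Bromide 13 is converted by Br/Li exchange (n-BuLi, THF, −78 °C) into the aryllithium F5, which adds to F4 to give the diarylmethanol F6. Ionic hydrogenation (Et3SiH, TFA, CH2Cl2) removes the hydroxyl group and returns to the route at 16.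

Step 4. Hydrazone formation may stall at the carbonyl next to the quaternary carbon, and hot KOH may cleave aryl methyl ethers in part. The fallback sets out from 10. NaBH4 in MeOH reduces the ketone to the alcohol F7 (epimers at the carbinol carbon). NaH, CS2 and MeI convert it into the S-methyl xanthate F8. Bu3SnH and AIBN in toluene at 110 °C (Barton–McCombie deoxygenation) then give 12, where the route is rejoined.

**Further compounds**

F1 | step 3 | 1,3-dibromo-3-methylbutan-2-one | CC(C)(Br)C(=O)CBr
F2 | step 3 | rac-3-(2,3-dimethoxy-5-methylphenyl)-2,2,3-trimethylcyclopentan-1-one | COc1cc(C)cc(C2(C)CCC(=O)C2(C)C)c1OC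
F3 | step 3 | (3S)-3-(2,3-dimethoxy-5-methylphenyl)-2,2,3-trimethylcyclopentan-1-one | COc1cc(C)cc([C@]2(C)CCC(=O)C2(C)C)c1OC
F4 | step 6 | 3,4-dimethoxy-5-[(1S)-1,2,2-trimethylcyclopentyl]benzaldehyde | COc1cc(C=O)cc([C@@]2(C)CCCC2(C)C)c1OC
F5 | step 6 | {2,3-dimethoxy-6-methyl-4-[(1S)-1,2,2-trimethylcyclopentyl]phenyl}lithium | COc1c([Li])c(C)cc([C@@]2(C)CCCC2(C)C)c1OC
F6 | step 6 | {2,3-dimethoxy-6-methyl-4-[(1S)-1,2,2-trimethylcyclopentyl]phenyl}{3,4-dimethoxy-5-[(1S)-1,2,2-trimethylcyclopentyl]phenyl}methanol (epimers at the carbinol carbon) | COc1c(C(O)c2cc(OC)c(OC)c([C@@]3(C)CCCC3(C)C)c2)c(C)cc([C@@]2(C)CCCC2(C)C)c1OC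
F7 | step 4 | (3S)-3-(2,3-dimethoxy-5-methylphenyl)-2,2,3-trimethylcyclopentan-1-ol (epimers at C1) | COc1cc(C)cc([C@@]2(C)CCC(O)C2(C)C)c1OC
F8 | step 4 | O-[(3S)-3-(2,3-dimethoxy-5-methylphenyl)-2,2,3-trimethylcyclopentyl] S-methyl carbonodithioate (epimers at C1) | COc1cc(C)cc([C@@]2(C)CCC(OC(=S)SC)C2(C)C)c1OC
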